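## Structural features

The target 27 is an unbranched chain of eight benzene rings (A to H) joined by seven diaryl ether oxygens; it carries 21 free phenolic hydroxyls and has no stereocentre, so no stereochemical relationship has to be set. Rings B, D and F are 3,5-dihydroxy-1,4-phenylenedioxy units, rings C, E and G are 3,4,5-trihydroxy-1,2-phenylenedioxy units with their ether oxygens on positions 1 and 6, ring A is a 2,4,6-trihydroxyphenyl cap and ring H a 3,4,5-trihydroxyphenyl cap. Each of the seven ether oxygens sits on at least one carbon that has oxygen on both neighbours (A1, B4, D4, F4, C6, E6, G6), so every ether is crowded and every ring is electron-rich. The free pyrogallol and phloroglucinol arrays are oxidised easily, most of all in base, and the free compound is very polar; the hydroxyls therefore have to stay masked until the last step. The real difficulty is the regiocontrolled formation of seven hindered, electron-rich diaryl ethers in a molecule in which 35 of the 48 ring carbons bear oxygen. The feature exploited is ring C: its ether carbons C1 and C6 lie para and ortho to C4 and C5, so a ring with formyl groups at C4 and C5 and fluorides at C1 and C6 is a twofold SNAr electrophile with two sites of different reactivity, and the formyl groups later become the C4 and C5 hydroxyls. Rings E and G show the same pattern, so one linchpin serves all three.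

## Logic of the disconnections

27 ⇒ 26. The nineteen O–CH3 bonds are cut. The free polyphenol cannot be carried through base or oxidant, and methyl is the one mask that survives every earlier step. The gain is a stable, non-polar precursor that can be chromatographed. The forward step must cleave all nineteen alkyl ethers without touching the seven diaryl ethers, under non-basic and non-oxidising conditions.

26 ⇒ 24. The C4–O and C5–O bonds of ring C are traced back to C4–CHO and C5–CHO. The two hydroxyls that crowd ring C thereby become the groups that activate it. The gain is an electrophilic ring C. The forward step needs two aryl migrations on a pentasubstituted ring with neighbouring formyl groups, without oxidation of the electron-rich rings A and H.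

24 ⇒ 9 + 4 + 22. The O–C1 and O–C6 bonds of ring C are cut. Both carbons are activated by the formyl groups, and the cut divides the octamer into pieces of two, one and five rings. The gain is the largest possible drop in size in one operation. The forward step must deliver the two phenoxides in a fixed order to the two different fluorides of 4.

22 ⇒ 21 ⇒ 20 ⇒ 18. Three functional-group cuts: the D1–O bond goes back to a D1–Br bond, the two O–CH3 bonds at E4 and E5 are removed, and the E4–O and E5–O bonds go back to formyl groups. The bromine is a latent hydroxyl that is inert to base, peracid and methylation. The gain is that ring E reaches the same dialdehyde form as ring C. The forward steps demand a clean twofold oxidation, a methylation and a hydroxylation of an unhindered aryl bromide.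

18 ⇒ 11 + 17. The O–E6 bond is cut. The gain is a trimer phenol and a two-ring fluoro dialdehyde that already holds the D4–O–E1 ether. The forward step must displace the less reactive, ortho-activated fluoride with an unhindered phenoxide.

17 ⇒ 16 ⇒ 15 ⇒ 13. The same three functional-group operations are applied to ring G: F1–O back to F1–Br, removal of the two O–CH3 bonds at G4 and G5, and G4–O and G5–O back to formyl groups. The demands are those of the ring E sequence, on a smaller molecule.

13 ⇒ 11 + 12. The O–G6 bond is cut. The gain is the same fluoro dialdehyde as above and a simple phenol, so one intermediate feeds two rings. The demand is again displacement of the ortho-activated fluoride.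

11 ⇒ 10 + 4. The ether bond para to a formyl group is cut. The gain is the linchpin and a purchasable bromophenol. The forward step must place the hindered phenoxide on the para-activated fluoride only and stop there.

9 ⇒ 7 ⇒ 5 + 6. The B4–O bond goes back to a formyl group, which activates the para fluoride; then the O–B1 bond is cut. The gain is two monomers. The forward steps need a hindered phenoxide to displace a moderately activated fluoride, and an oxidation that spares ring A.

4 ⇒ 1. The bond between the ring carbon that becomes C5 and its formyl carbon is cut. The gain is a benzaldehyde that already has the fluorides, the methoxy group and one formyl group in place. The forward step must metalate next to the masked formyl group and not between methoxy and fluorine.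

## Other disconnections considered

Alternative 1: The cut goes through ring C itself, at C1–C2, so that the ring arises from a four-membered ring carrying a methoxyvinyl unit. To deliver the C5 oxygen the cyclobutenone must also carry a 3-methoxy group, and A1 is drawn that way. In the forward step, heating A1 would open the cyclobutenone to a dienylketene, which would close by 6π electrocyclisation and tautomerise to the CD dimer A2 with a free C1 phenol.
- In its favour: all five oxygens of ring C are placed by construction, the C1 hydroxyl is differentiated without any oxidation, the conditions are neutral and thermal, and no neighbouring formyl groups appear. On regiochemical certainty for ring C it is the better plan, and like the chosen plan it creates no stereocentre.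
- Against it: A1 requires addition of a vinyl-metal reagent to one of two nearly equal carbonyl groups of an unsymmetrical four-membered precursor, followed by O-methylation of a tertiary alkoxide. The step builds one ring and no new inter-ring bond. The hindered ethers at C1–O–B4 and D4–O–E1 remain to be made, with the crowded B4 carbon having to act as the electrophile. The sequence would have to be repeated for rings E and G.
- Comparison: the chosen key step makes two inter-ring bonds and unites three fragments, where this one makes a dimer. The pericyclic cascade has no site-selectivity question between two fluorides, which is a point for it. In step economy it is clearly longer.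

Alternative 2: The cut removes ring A, at A2–A3 and A5–A6, leaving a heptamer whose B1 oxygen carries a malonate (A3) and a three-carbon keto diester (A4). In the forward step the bis-enolate of A4 would be acylated twice by the ester groups of A3 and the ring would enolise to the phloroglucinol diester A5. Saponification and decarboxylation would then be needed before the final deprotection.
- In its favour: ring A, the ring most easily attacked by peracid, would never meet an oxidant, which is a real advantage over the chosen plan. It forms two skeletal bonds in one step, equal to the chosen key step, and closes a ring as well.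
- Against it: the hard part of the molecule, the ethers of rings C, E and G, lies wholly inside A3 and is not addressed. The annulation would be run last, on the most valuable intermediate. The acidic malonate hydrogen of A3 can be removed by the bis-enolate, which deactivates both ester groups, and A4 can condense with itself.
- Comparison: the A–B ether costs only two steps from monomers in the chosen plan, against at least three late, linear steps here. Mechanistically a double Claisen condensation is sound for simple malonates but is not matched to a hindered aryloxymalonate.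

Alternative 3: The cut is at the C–O bonds of C4, E4, G4 and H4, which are traced back to four formyl groups in the tetra-aldehyde A6. In the forward step a peracid would convert the four formyl groups into formates, and methanolysis would give the tetraphenol A7, ready for global demethylation.
- In its favour: each formyl group stands alone between two methoxy groups, the best kind of substrate for a Dakin oxidation, with none of the complications of neighbouring formyl groups. Here it is better than the chosen plan. It needs no re-methylation, which saves the two methylation steps of the chosen route, and it uses the same oxidation mechanism, so on that point the two are equal.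
- Against it: the step forms no inter-ring bond, so the whole skeleton of A6 must already exist. A single formyl group at position 4 activates only position 1 of its ring, so the O–C6 bonds of rings C, E and G get no help and one ether is made per formyl group, not two. Four oxidations must all go to completion on one large molecule that contains ring A.
- Comparison: the end game is as short as the chosen one, but the way to A6 is longer and linear.

Key step: step 13

Remarks on the chemistry:
- The structures of 9, 4, 22 and 24 were re-derived ring by ring from 27 and are consistent. Nineteen methyl ethers plus two formyl groups account for the 21 hydroxyls, and the formyl groups of 4 sit para to the fluoride that becomes C1 and ortho to the one that becomes C6.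
- The pentamer 22 is built by running the same linchpin chemistry twice more (rings G and E), with a bromine atom as the latent F1 and D1 hydroxyl. This takes nine steps from 4.
- The fluoro monoether 11 is needed for both ring G and ring E. It is therefore made once, isolated and divided between steps 5 and 9. The key step keeps both displacements in one flask.
- DMSO is used in place of DMF and the mixtures are kept dry, so that neither dimethylamine nor hydroxide competes at the fluorides or attacks the neighbouring formyl groups.
- Assumption: 4-bromo-2,6-dimethoxyphenol 10 is taken as a purchasable starting material.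

## Route

Step 1
Reactants: 1 4,5-difluoro-2-methoxybenzaldehyde
Product: 4 3,4-difluoro-6-methoxyphthalaldehyde, via lithium amino alkoxide adduct 2 (not isolated), via ring-lithiated amino alkoxide 3 (not isolated)
Conditions: Me2NCH2CH2N(Me)Li (from the amine and n-BuLi), THF, −78 °C; n-BuLi, −78 °C; DMF, −78 → 0 °C; aq. HCl
Reagents that add atoms: N,N-dimethylformamide, CN(C)C=O
Why: Directed ortho-metalation with an in situ α-amino alkoxide: the lithium amide adds to the formyl group of 1, masking it and making it a chelating director, so n-BuLi should remove the one hydrogen that is ortho to both this group and a fluorine and not the one between methoxy and fluorine. DMF formylates the aryllithium and acidic work-up releases both formyl groups; holding −78 °C should prevent loss of LiF to an aryne.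

Step 2
Reactants: 5 2,4,6-trimethoxyphenol; 6 4-fluoro-2,6-dimethoxybenzaldehyde
Product: 7 2,6-dimethoxy-4-(2,4,6-trimethoxyphenoxy)benzaldehyde
Conditions: Cs2CO3, DMSO, 110 °C, argon
Reagents that add atoms: none
Why: SNAr diaryl ether synthesis: the fluoride of 6 is para to the formyl group, which stabilises the Meisenheimer complex formed by the electron-rich though crowded phenoxide of 5. Argon protects the oxidisable phenoxide.

Step 3
Reactants: 7 2,6-dimethoxy-4-(2,4,6-trimethoxyphenoxy)benzaldehyde
Product: 9 2,6-dimethoxy-4-(2,4,6-trimethoxyphenoxy)phenol, via aryl formate 8 (not isolated)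
Conditions: 30% H2O2, cat. H2SO4, MeOH, rt
Reagents that add atoms: hydrogen peroxide, OO
Why: Acid-catalysed Dakin (Baeyer–Villiger) oxidation: the aryl group, with two ortho methoxy groups and a para aryloxy group, should migrate in preference to hydrogen, and the formate 8 is methanolysed in the same flask. Hydrogen peroxide with catalytic acid is less likely than a peracid to hydroxylate the electron-rich ring A.

Step 4
Reactants: 10 4-bromo-2,6-dimethoxyphenol; 4 3,4-difluoro-6-methoxyphthalaldehyde
Product: 11 4-(4-bromo-2,6-dimethoxyphenoxy)-3-fluoro-6-methoxyphthalaldehyde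
Conditions: Cs2CO3, DMSO, 4 Å MS, 25 °C, argon (slight excess of 4)
Reagents that add atoms: none
Why: SNAr: the hindered cesium phenoxide of 10 should add to the fluorine-bearing carbon that is para to a formyl group and meta to the methoxy group, while the other fluoride, ortho-activated only and para to the methoxy donor, should stay at 25 °C. The aryl bromide is not activated and should be untouched. 11 is isolated because it feeds both ring G (step 5) and ring E (step 9), and its isolation lets the site of the first displacement be proven before the key step.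

Step 5
Reactants: 11 4-(4-bromo-2,6-dimethoxyphenoxy)-3-fluoro-6-methoxyphthalaldehyde; 12 3,4,5-trimethoxyphenol
Product: 13 4-(4-bromo-2,6-dimethoxyphenoxy)-6-methoxy-3-(3,4,5-trimethoxyphenoxy)phthalaldehyde
Conditions: Cs2CO3, DMSO, 4 Å MS, 90 °C, argon
Reagents that add atoms: none
Why: Second SNAr on the same ring: on heating, the unhindered phenoxide of 12 should displace the remaining fluoride, which is ortho to a formyl group. This completes ring G with both of its ether bonds and models the second stage of the key step.

Step 6
Reactants: 13 4-(4-bromo-2,6-dimethoxyphenoxy)-6-methoxy-3-(3,4,5-trimethoxyphenoxy)phthalaldehyde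
Product: 15 4-(4-bromo-2,6-dimethoxyphenoxy)-6-methoxy-3-(3,4,5-trimethoxyphenoxy)benzene-1,2-diol, via bis-formate 14 (not isolated)
Conditions: mCPBA, CH2Cl2, 0 °C → rt; aq. Na2S2O3/NaHCO3 wash; then MeOH, cat. HCl, rt, argon
Reagents that add atoms: mCPBA (3-chloroperoxybenzoic acid), OOC(=O)c1cccc(Cl)c1
Why: Twofold Dakin (Baeyer–Villiger) oxidation: each migrating ring carbon has an ortho or para oxygen donor, so aryl migration to the formates is expected. Acidic methanolysis after removal of the peracid frees the catechol without exposing it to oxidant or base.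

Step 7
Reactants: 15 4-(4-bromo-2,6-dimethoxyphenoxy)-6-methoxy-3-(3,4,5-trimethoxyphenoxy)benzene-1,2-diol
Product: 16 5-bromo-1,3-dimethoxy-2-[3,4,5-trimethoxy-2-(3,4,5-trimethoxyphenoxy)phenoxy]benzene
Conditions: MeI, K2CO3, DMF, rt → 40 °C, argon
Reagents that add atoms: iodomethane, CI
Why: Williamson O-methylation of both catechol hydroxyls; it gives ring G its trimethoxy pattern and makes the trimer inert to the later base and peracid steps.

Step 8
Reactants: 16 5-bromo-1,3-dimethoxy-2-[3,4,5-trimethoxy-2-(3,4,5-trimethoxyphenoxy)phenoxy]benzene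
Product: 17 3,5-dimethoxy-4-[3,4,5-trimethoxy-2-(3,4,5-trimethoxyphenoxy)phenoxy]phenol
Conditions: Pd2(dba)3 (cat.), tBuXPhos (cat.), KOH, 1,4-dioxane/H2O, 100 °C; then aq. HCl
Reagents that add atoms: potassium hydroxide, [K+].[OH-]
Why: Palladium-catalysed hydroxylation of an aryl bromide: oxidative addition to zerovalent palladium, exchange of bromide for hydroxide and C–O reductive elimination promoted by the bulky biaryl phosphine. The bromide is unhindered and the substrate has only base-stable ethers.

Step 9
Reactants: 11 4-(4-bromo-2,6-dimethoxyphenoxy)-3-fluoro-6-methoxyphthalaldehyde; 17 3,5-dimethoxy-4-[3,4,5-trimethoxy-2-(3,4,5-trimethoxyphenoxy)phenoxy]phenol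
Product: 18 4-(4-bromo-2,6-dimethoxyphenoxy)-3-{3,5-dimethoxy-4-[3,4,5-trimethoxy-2-(3,4,5-trimethoxyphenoxy)phenoxy]phenoxy}-6-methoxyphthalaldehyde
Conditions: Cs2CO3, DMSO, 4 Å MS, 90 °C, argon
Reagents that add atoms: none
Why: The same SNAr as step 5: the unhindered F1 phenoxide of 17 should displace the ortho-activated fluoride of 11 on heating. This forms the E6–O bond and completes ring E, whose E1 ether is already in 11.

Step 10
Reactants: 18 bromo pentamer dialdehyde (formyl groups at E4 and E5)
Product: 20 bromo pentamer E4,E5-diol, via bis-formate 19 (not isolated)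
Conditions: mCPBA, CH2Cl2, 0 °C → rt; aq. Na2S2O3/NaHCO3 wash; then MeOH, cat. HCl, rt, argon
Reagents that add atoms: mCPBA (3-chloroperoxybenzoic acid), OOC(=O)c1cccc(Cl)c1
Why: Twofold Dakin (Baeyer–Villiger) oxidation as in step 6; both formyl groups sit on an oxygen-rich ring whose carbons should migrate readily, and the formates are cleaved by acidic methanolysis.

Step 11
Reactants: 20 bromo pentamer E4,E5-diol
Product: 21 permethylated DEFGH pentamer with bromine at D1
Conditions: MeI, K2CO3, DMF, rt → 40 °C, argon
Reagents that add atoms: iodomethane, CI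
Why: Williamson O-methylation of the catechol, as in step 7; ring E becomes the trimethoxy ring.

Step 12
Reactants: 21 permethylated DEFGH pentamer with bromine at D1
Product: 22 permethylated DEFGH pentamer with free D1 phenol
Conditions: Pd2(dba)3 (cat.), tBuXPhos (cat.), KOH, 1,4-dioxane/H2O, 100 °C; then aq. HCl
Reagents that add atoms: potassium hydroxide, [K+].[OH-]
Why: Palladium-catalysed hydroxylation of the unhindered D1 bromide, as in step 8; all other groups are ethers that are stable to hot hydroxide.

Step 13
Reactants: 9 2,6-dimethoxy-4-(2,4,6-trimethoxyphenoxy)phenol; 4 3,4-difluoro-6-methoxyphthalaldehyde; 22 permethylated DEFGH pentamer with free D1 phenol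
Product: 24 octamer dialdehyde (formyl groups at C4 and C5; nineteen methyl ethers), via fluoro monoether 23 (not isolated)
Conditions: Cs2CO3, DMSO, 4 Å MS, 25 °C (9 + 4); then add 22, 90 °C
Reagents that add atoms: none
Why: Both bonds form by addition–elimination (SNAr): each cesium phenoxide adds to a fluorine-bearing carbon of 4 to give a Meisenheimer complex whose charge is taken up by a formyl group, and fluoride leaves. The closest known reaction type is the diaryl ether synthesis from fluorobenzaldehydes and phenoxides under carbonate in a dipolar aprotic solvent, run twice on one ring as in steps 4, 5 and 9. No ring closes and no stereocentre forms. The selectivity needed is the order of the two displacements. The fluoride at the future C1 is para to the C4 formyl group, meta to the methoxy group and flanked by a hydrogen, so it should react at 25 °C with the crowded 2,6-dimethoxyphenoxide of 9. The fluoride at the future C6 is only ortho-activated, lies para to the methoxy donor and becomes flanked by the new aryloxy group, so it should stay in 23 until 22 is added and the mixture is heated. The unhindered D1 phenoxide of 22 is matched to this more crowded and less reactive site. Dry DMSO keeps hydroxide and dimethylamine away from the fluorides and the neighbouring formyl groups.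

Step 14
Reactants: 24 octamer dialdehyde (formyl groups at C4 and C5; nineteen methyl ethers)
Product: 26 octamer C4,C5-diol (nineteen methyl ethers), via bis-formate 25 (not isolated)
Conditions: mCPBA (2.2 equiv), CH2Cl2, 0 °C; aq. Na2S2O3/NaHCO3 wash; then MeOH, cat. HCl, rt, argon
Reagents that add atoms: mCPBA (3-chloroperoxybenzoic acid), OOC(=O)c1cccc(Cl)c1
Why: Twofold Dakin (Baeyer–Villiger) oxidation as in steps 6 and 10: C4 has an ortho methoxy and a para aryloxy donor and C5 an ortho aryloxy donor, so both ring carbons should migrate. A small excess of peracid at 0 °C is used to spare ring A.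

Step 15
Reactants: 26 octamer C4,C5-diol (nineteen methyl ethers)
Product: 27 target CNP0206369.0 (21 free hydroxyls)
Conditions: BBr3 (large excess), CH2Cl2, −78 °C → rt; then H2O, 0 °C, argon
Reagents that add atoms: none
Why: Lewis acid cleavage of aryl methyl ethers: BBr3 binds each methoxy oxygen and bromide removes the methyl group as bromomethane, while the diaryl ethers offer no alkyl carbon for SN2 attack and should survive. Hydrolysis of the aryl borates gives the 21 hydroxyls; work-up under argon protects the pyrogallol units.

## Compound list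

1 | 4,5-difluoro-2-methoxybenzaldehyde | COc1cc(F)c(F)cc1C=O | starting material
2 | lithium {[2-(dimethylamino)ethyl](methyl)amino}(4,5-difluoro-2-methoxyphenyl)methanolate (racemic, transient) | COc1cc(F)c(F)cc1C(O[Li])N(C)CCN(C)C | intermediate
3 | 6-lithio derivative of 2 (lithium on the ring carbon between the fluorine and the amino alkoxide carbon) | COc1cc(F)c(F)c([Li])c1C(O[Li])N(C)CCN(C)C | intermediate
4 | 3,4-difluoro-6-methoxyphthalaldehyde (ring C, E and G linchpin) | COc1cc(F)c(F)c(C=O)c1C=O | intermediate
5 | 2,4,6-trimethoxyphenol | COc1cc(OC)c(O)c(OC)c1 | starting material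
6 | 4-fluoro-2,6-dimethoxybenzaldehyde | COc1cc(F)cc(OC)c1C=O | starting material
7 | 2,6-dimethoxy-4-(2,4,6-trimethoxyphenoxy)benzaldehyde | COc1cc(OC)c(Oc2cc(OC)c(C=O)c(OC)c2)c(OC)c1 | intermediate
8 | 2,6-dimethoxy-4-(2,4,6-trimethoxyphenoxy)phenyl formate | COc1cc(OC)c(Oc2cc(OC)c(OC=O)c(OC)c2)c(OC)c1 | intermediate
9 | 2,6-dimethoxy-4-(2,4,6-trimethoxyphenoxy)phenol (AB dimer phenol) | COc1cc(OC)c(Oc2cc(OC)c(O)c(OC)c2)c(OC)c1 | intermediate
10 | 4-bromo-2,6-dimethoxyphenol | COc1cc(Br)cc(OC)c1O | starting material
11 | 4-(4-bromo-2,6-dimethoxyphenoxy)-3-fluoro-6-methoxyphthalaldehyde (fluoro monoether for rings G and E) | Brc1cc(OC)c(Oc2cc(OC)c(C=O)c(C=O)c2F)c(OC)c1 | intermediate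
12 | 3,4,5-trimethoxyphenol | COc1cc(O)cc(OC)c1OC | starting material
13 | 4-(4-bromo-2,6-dimethoxyphenoxy)-6-methoxy-3-(3,4,5-trimethoxyphenoxy)phthalaldehyde (bromo FGH trimer, formyl groups at G4 and G5) | Brc1cc(OC)c(Oc2cc(OC)c(C=O)c(C=O)c2Oc2cc(OC)c(OC)c(OC)c2)c(OC)c1 | intermediate
14 | bis-formate of 15 (formyloxy groups at G4 and G5) | Brc1cc(OC)c(Oc2cc(OC)c(OC=O)c(OC=O)c2Oc2cc(OC)c(OC)c(OC)c2)c(OC)c1 | intermediate
15 | 4-(4-bromo-2,6-dimethoxyphenoxy)-6-methoxy-3-(3,4,5-trimethoxyphenoxy)benzene-1,2-diol | Brc1cc(OC)c(Oc2cc(OC)c(O)c(O)c2Oc2cc(OC)c(OC)c(OC)c2)c(OC)c1 | intermediate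
16 | 5-bromo-1,3-dimethoxy-2-[3,4,5-trimethoxy-2-(3,4,5-trimethoxyphenoxy)phenoxy]benzene | Brc1cc(OC)c(Oc2cc(OC)c(OC)c(OC)c2Oc2cc(OC)c(OC)c(OC)c2)c(OC)c1 | intermediate
17 | 3,5-dimethoxy-4-[3,4,5-trimethoxy-2-(3,4,5-trimethoxyphenoxy)phenoxy]phenol (FGH trimer phenol) | Oc1cc(OC)c(Oc2cc(OC)c(OC)c(OC)c2Oc2cc(OC)c(OC)c(OC)c2)c(OC)c1 | intermediate
18 | 4-(4-bromo-2,6-dimethoxyphenoxy)-3-{3,5-dimethoxy-4-[3,4,5-trimethoxy-2-(3,4,5-trimethoxyphenoxy)phenoxy]phenoxy}-6-methoxyphthalaldehyde (bromo pentamer, formyl groups at E4 and E5) | Brc1cc(OC)c(Oc2cc(OC)c(C=O)c(C=O)c2Oc2cc(OC)c(Oc3cc(OC)c(OC)c(OC)c3Oc3cc(OC)c(OC)c(OC)c3)c(OC)c2)c(OC)c1 | intermediate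
19 | bis-formate of 20 (formyloxy groups at E4 and E5) | Brc1cc(OC)c(Oc2cc(OC)c(OC=O)c(OC=O)c2Oc2cc(OC)c(Oc3cc(OC)c(OC)c(OC)c3Oc3cc(OC)c(OC)c(OC)c3)c(OC)c2)c(OC)c1 | intermediate
20 | bromo pentamer E4,E5-diol (18 with hydroxyls in place of both formyl groups) | Brc1cc(OC)c(Oc2cc(OC)c(O)c(O)c2Oc2cc(OC)c(Oc3cc(OC)c(OC)c(OC)c3Oc3cc(OC)c(OC)c(OC)c3)c(OC)c2)c(OC)c1 | intermediate
21 | permethylated DEFGH pentamer with bromine at D1 (thirteen methyl ethers) | Brc1cc(OC)c(Oc2cc(OC)c(OC)c(OC)c2Oc2cc(OC)c(Oc3cc(OC)c(OC)c(OC)c3Oc3cc(OC)c(OC)c(OC)c3)c(OC)c2)c(OC)c1 | intermediate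
22 | permethylated DEFGH pentamer with free D1 phenol (thirteen methyl ethers) | Oc1cc(OC)c(Oc2cc(OC)c(OC)c(OC)c2Oc2cc(OC)c(Oc3cc(OC)c(OC)c(OC)c3Oc3cc(OC)c(OC)c(OC)c3)c(OC)c2)c(OC)c1 | intermediate
23 | 4-[2,6-dimethoxy-4-(2,4,6-trimethoxyphenoxy)phenoxy]-3-fluoro-6-methoxyphthalaldehyde (ABC trimer, fluorine at C6) | COc1cc(OC)c(Oc2cc(OC)c(Oc3cc(OC)c(C=O)c(C=O)c3F)c(OC)c2)c(OC)c1 | intermediate
24 | octamer dialdehyde: rings A to H, formyl groups at C4 and C5, nineteen methyl ethers | COc1cc(OC)c(Oc2cc(OC)c(Oc3cc(OC)c(C=O)c(C=O)c3Oc3cc(OC)c(Oc4cc(OC)c(OC)c(OC)c4Oc4cc(OC)c(Oc5cc(OC)c(OC)c(OC)c5Oc5cc(OC)c(OC)c(OC)c5)c(OC)c4)c(OC)c3)c(OC)c2)c(OC)c1 | intermediate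
25 | octamer bis-formate: formyloxy groups at C4 and C5, nineteen methyl ethers | COc1cc(OC)c(Oc2cc(OC)c(Oc3cc(OC)c(OC=O)c(OC=O)c3Oc3cc(OC)c(Oc4cc(OC)c(OC)c(OC)c4Oc4cc(OC)c(Oc5cc(OC)c(OC)c(OC)c5Oc5cc(OC)c(OC)c(OC)c5)c(OC)c4)c(OC)c3)c(OC)c2)c(OC)c1 | intermediate
26 | octamer C4,C5-diol, nineteen methyl ethers | COc1cc(OC)c(Oc2cc(OC)c(Oc3cc(OC)c(O)c(O)c3Oc3cc(OC)c(Oc4cc(OC)c(OC)c(OC)c4Oc4cc(OC)c(Oc5cc(OC)c(OC)c(OC)c5Oc5cc(OC)c(OC)c(OC)c5)c(OC)c4)c(OC)c3)c(OC)c2)c(OC)c1 | intermediate
27 | CNP0206369.0: octameric polyhydroxylated diaryl ether, 21 hydroxyls, achiral | Oc1cc(O)c(Oc2cc(O)c(Oc3cc(O)c(O)c(O)c3Oc3cc(O)c(Oc4cc(O)c(O)c(O)c4Oc4cc(O)c(Oc5cc(O)c(O)c(O)c5Oc5cc(O)c(O)c(O)c5)c(O)c4)c(O)c3)c(O)c2)c(O)c1 | target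

## Step count and least certain steps

Total step count: 15. Longest linear sequence: 13 steps (step 1, then steps 4 to 15, from 1 to 27). The AB branch (steps 2 and 3) joins at step 13.

Step 13 (key step; steps 4, 5 and 9 carry the same risks on cheaper material). The second displacement may stall with the large pentamer phenoxide. Prolonged heating could then bring exchange of the aryloxy group already at C1, or disproportionation of the neighbouring formyl groups by traces of hydroxide. Some attack of the first phenoxide at the wrong fluoride is also possible. The fallback changes the fragment partition, so that the slow displacement is always done with a cheap or less advanced phenol in excess. It sets out from 23, made from 9 and 4 as in the first stage of step 13 and isolated. The remaining fluoride is displaced by the small, known phenol 4-(benzyloxy)-3,5-dimethoxyphenol F1 in excess (Cs2CO3, DMSO, 90 °C) to give the ABCD tetramer dialdehyde F2. Twofold Dakin oxidation (mCPBA, then MeOH and cat. HCl) by way of the tetramer bis-formate F3 gives the tetramer C4,C5-diol F4. Methylation (MeI, K2CO3) gives the permethylated tetramer benzyl ether F5, and hydrogenolysis (H2, Pd/C, EtOAc) gives the hindered tetramer D4 phenol F6. F6 then takes the place of 9 in a one-pot sequence with 4, passing through the pentamer fluoro dialdehyde F7 without isolation, and the trimer phenol 17 is added in excess to give the octamer E4,E5-dialdehyde F8. Dakin oxidation by way of the octamer E4,E5-bis-formate F9 gives the octamer E4,E5-diol F10, and BBr3 brings the fallback back to the route at 27.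

Step 1. Lithiation may occur between the methoxy group and fluorine instead of next to the amino alkoxide, or the ortho-fluoro aryllithium may lose LiF to an aryne. The fallback fixes the site through a directing group on the aldehyde. It sets out from 1. Bromination of the only C–H ortho to the formyl group with Pd(OAc)2 (divalent palladium), an anthranilic acid as transient imine directing group and NBS gives 2-bromo-3,4-difluoro-6-methoxybenzaldehyde F11. Acetalisation with ethylene glycol and TsOH gives 2-(2-bromo-3,4-difluoro-6-methoxyphenyl)-1,3-dioxolane F12. Bromine–magnesium exchange (iPrMgCl·LiCl, −20 °C) and DMF give the monoprotected dialdehyde 2-(1,3-dioxolan-2-yl)-5,6-difluoro-3-methoxybenzaldehyde F13, which aqueous acid hydrolyses in the work-up to 4, where the route resumes.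

Step 14 (steps 6 and 10 share the risk on smaller substrates). The second aryl migration may lag after the first, and the excess peracid then needed may oxidise the electron-rich rings A and H. Hydrogen migration to a carboxylic acid next to the remaining formyl group is also possible. The fallback divides the oxidation into two steps with different mechanisms. It sets out from 24. One equivalent of mCPBA gives the octamer mono-formate F14, and methanolysis gives the octamer hydroxy aldehyde F15, with a C4 hydroxyl beside the C5 formyl group. The regioisomer would serve equally, since either is an ortho-hydroxybenzaldehyde. The classical alkaline Dakin oxidation (H2O2, NaOH, aqueous THF, 0 °C, argon), in which hydroperoxide adds to the formyl group and no electrophilic peracid is present, then gives 26, where the route resumes.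

Step 15. Cleavage of all nineteen ethers may be incomplete, leaving partially methylated congeners that cannot be separated from the very polar product, and the pyrogallol units may oxidise during isolation. The fallback changes the isolation to derivatise, purify and release. It sets out from 26. After BBr3 treatment the crude polyphenol is acetylated at once (Ac2O, pyridine) to the henicosaacetate F16, which can be chromatographed on silica. Incompletely demethylated acetates are separated there and sent through the demethylation again. Acid-catalysed methanolysis (HCl in MeOH, argon) then releases 27.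

## Further compounds

F1 | step 13 | 4-(benzyloxy)-3,5-dimethoxyphenol | Oc1cc(OC)c(OCc2ccccc2)c(OC)c1
F2 | step 13 | ABCD tetramer dialdehyde: formyl groups at C4 and C5, benzyl ether at D4, eight methyl ethers | COc1cc(OC)c(Oc2cc(OC)c(Oc3cc(OC)c(C=O)c(C=O)c3Oc3cc(OC)c(OCc4ccccc4)c(OC)c3)c(OC)c2)c(OC)c1
F3 | step 13 | ABCD tetramer bis-formate: formyloxy groups at C4 and C5, benzyl ether at D4 | COc1cc(OC)c(Oc2cc(OC)c(Oc3cc(OC)c(OC=O)c(OC=O)c3Oc3cc(OC)c(OCc4ccccc4)c(OC)c3)c(OC)c2)c(OC)c1
F4 | step 13 | ABCD tetramer C4,C5-diol, benzyl ether at D4 | COc1cc(OC)c(Oc2cc(OC)c(Oc3cc(OC)c(O)c(O)c3Oc3cc(OC)c(OCc4ccccc4)c(OC)c3)c(OC)c2)c(OC)c1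
F5 | step 13 | permethylated ABCD tetramer with benzyl ether at D4 | COc1cc(OC)c(Oc2cc(OC)c(Oc3cc(OC)c(OC)c(OC)c3Oc3cc(OC)c(OCc4ccccc4)c(OC)c3)c(OC)c2)c(OC)c1
F6 | step 13 | permethylated ABCD tetramer with free D4 phenol | COc1cc(OC)c(Oc2cc(OC)c(Oc3cc(OC)c(OC)c(OC)c3Oc3cc(OC)c(O)c(OC)c3)c(OC)c2)c(OC)c1
F7 | step 13 | ABCDE pentamer fluoro dialdehyde: formyl groups at E4 and E5, fluorine at E6 | COc1cc(OC)c(Oc2cc(OC)c(Oc3cc(OC)c(OC)c(OC)c3Oc3cc(OC)c(Oc4cc(OC)c(C=O)c(C=O)c4F)c(OC)c3)c(OC)c2)c(OC)c1
F8 | step 13 | octamer dialdehyde with formyl groups at E4 and E5, nineteen methyl ethers | COc1cc(OC)c(Oc2cc(OC)c(Oc3cc(OC)c(OC)c(OC)c3Oc3cc(OC)c(Oc4cc(OC)c(C=O)c(C=O)c4Oc4cc(OC)c(Oc5cc(OC)c(OC)c(OC)c5Oc5cc(OC)c(OC)c(OC)c5)c(OC)c4)c(OC)c3)c(OC)c2)c(OC)c1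
F9 | step 13 | octamer bis-formate with formyloxy groups at E4 and E5, nineteen methyl ethers | COc1cc(OC)c(Oc2cc(OC)c(Oc3cc(OC)c(OC)c(OC)c3Oc3cc(OC)c(Oc4cc(OC)c(OC=O)c(OC=O)c4Oc4cc(OC)c(Oc5cc(OC)c(OC)c(OC)c5Oc5cc(OC)c(OC)c(OC)c5)c(OC)c4)c(OC)c3)c(OC)c2)c(OC)c1
F10 | step 13 | octamer E4,E5-diol, nineteen methyl ethers | COc1cc(OC)c(Oc2cc(OC)c(Oc3cc(OC)c(OC)c(OC)c3Oc3cc(OC)c(Oc4cc(OC)c(O)c(O)c4Oc4cc(OC)c(Oc5cc(OC)c(OC)c(OC)c5Oc5cc(OC)c(OC)c(OC)c5)c(OC)c4)c(OC)c3)c(OC)c2)c(OC)c1
F11 | step 1 | 2-bromo-3,4-difluoro-6-methoxybenzaldehyde | COc1cc(F)c(F)c(Br)c1C=O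
F12 | step 1 | 2-(2-bromo-3,4-difluoro-6-methoxyphenyl)-1,3-dioxolane | COc1cc(F)c(F)c(Br)c1C1OCCO1
F13 | step 1 | 2-(1,3-dioxolan-2-yl)-5,6-difluoro-3-methoxybenzaldehyde | COc1cc(F)c(F)c(C=O)c1C1OCCO1
F14 | step 14 | octamer mono-formate: formyloxy group at C4, formyl group at C5, nineteen methyl ethers | COc1cc(OC)c(Oc2cc(OC)c(Oc3cc(OC)c(OC=O)c(C=O)c3Oc3cc(OC)c(Oc4cc(OC)c(OC)c(OC)c4Oc4cc(OC)c(Oc5cc(OC)c(OC)c(OC)c5Oc5cc(OC)c(OC)c(OC)c5)c(OC)c4)c(OC)c3)c(OC)c2)c(OC)c1
F15 | step 14 | octamer hydroxy aldehyde: hydroxyl at C4, formyl group at C5, nineteen methyl ethers | COc1cc(OC)c(Oc2cc(OC)c(Oc3cc(OC)c(O)c(C=O)c3Oc3cc(OC)c(Oc4cc(OC)c(OC)c(OC)c4Oc4cc(OC)c(Oc5cc(OC)c(OC)c(OC)c5Oc5cc(OC)c(OC)c(OC)c5)c(OC)c4)c(OC)c3)c(OC)c2)c(OC)c1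
F16 | step 15 | henicosaacetate of 27 (all 21 hydroxyls acetylated) | CC(=O)Oc1cc(OC(C)=O)c(Oc2cc(OC(C)=O)c(Oc3cc(OC(C)=O)c(OC(C)=O)c(OC(C)=O)c3Oc3cc(OC(C)=O)c(Oc4cc(OC(C)=O)c(OC(C)=O)c(OC(C)=O)c4Oc4cc(OC(C)=O)c(Oc5cc(OC(C)=O)c(OC(C)=O)c(OC(C)=O)c5Oc5cc(OC(C)=O)c(OC(C)=O)c(OC(C)=O)c5)c(OC(C)=O)c4)c(OC(C)=O)c3)c(OC(C)=O)c2)c(OC(C)=O)c1
A1 | alternative 1 | 2-(4-benzyloxy-3,5-dimethoxyphenoxy)-3,4-dimethoxy-4-(1-methoxyvinyl)cyclobut-2-en-1-one (racemic) | COC(=C)C1(OC)C(OC)=C(Oc2cc(OC)c(OCc3ccccc3)c(OC)c2)C1=O
A2 | alternative 1 | 2-(4-benzyloxy-3,5-dimethoxyphenoxy)-3,4,5-trimethoxyphenol (CD dimer) | COc1cc(O)c(Oc2cc(OC)c(OCc3ccccc3)c(OC)c2)c(OC)c1OC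
A3 | alternative 2 | dimethyl 2-(heptamer-B1-oxy)malonate: permethylated BCDEFGH heptamer bound through the B1 oxygen to the malonate carbon | COC(=O)C(Oc1cc(OC)c(Oc2cc(OC)c(OC)c(OC)c2Oc2cc(OC)c(Oc3cc(OC)c(OC)c(OC)c3Oc3cc(OC)c(Oc4cc(OC)c(OC)c(OC)c4Oc4cc(OC)c(OC)c(OC)c4)c(OC)c3)c(OC)c2)c(OC)c1)C(=O)OC
A4 | alternative 2 | dimethyl 3-oxoglutarate | COC(=O)CC(=O)CC(=O)OC
A5 | alternative 2 | octamer with ring A as dimethyl 2,4,6-trihydroxyisophthalate, other rings permethylated | COC(=O)c1c(O)c(C(=O)OC)c(O)c(Oc2cc(OC)c(Oc3cc(OC)c(OC)c(OC)c3Oc3cc(OC)c(Oc4cc(OC)c(OC)c(OC)c4Oc4cc(OC)c(Oc5cc(OC)c(OC)c(OC)c5Oc5cc(OC)c(OC)c(OC)c5)c(OC)c4)c(OC)c3)c(OC)c2)c1O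
A6 | alternative 3 | octamer tetra-aldehyde: formyl groups at C4, E4, G4 and H4, seventeen methyl ethers | COc1cc(OC)c(Oc2cc(OC)c(Oc3cc(OC)c(C=O)c(OC)c3Oc3cc(OC)c(Oc4cc(OC)c(C=O)c(OC)c4Oc4cc(OC)c(Oc5cc(OC)c(C=O)c(OC)c5Oc5cc(OC)c(C=O)c(OC)c5)c(OC)c4)c(OC)c3)c(OC)c2)c(OC)c1
A7 | alternative 3 | octamer tetraphenol: hydroxyls at C4, E4, G4 and H4, seventeen methyl ethers | COc1cc(OC)c(Oc2cc(OC)c(Oc3cc(OC)c(O)c(OC)c3Oc3cc(OC)c(Oc4cc(OC)c(O)c(OC)c4Oc4cc(OC)c(Oc5cc(OC)c(O)c(OC)c5Oc5cc(OC)c(O)c(OC)c5)c(OC)c4)c(OC)c3)c(OC)c2)c(OC)c1
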